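# Design of a synthesis of (2R,3S,4R)-4-(2,4-dihydroxy-3-methoxyphenyl)-2-(3,4-dihydroxyphenyl)chromane-3,7-diol (18)

## The problem

Compound 18 is a 4-arylflavan-3-ol. Its benzene ring (ring A, 7-hydroxyl) is fused to a pyran (ring C) that carries a catechol (ring B) on C2, a hydroxyl on C3 and a 2,4-dihydroxy-3-methoxyphenyl group (ring D) on C4. A synthesis has to join rings A, B and D through the chain C2–C3–C4 and close ring C through O1; C4 is a diarylmethine between two very electron-rich arenes, and all three chain carbons are stereocentres. The configuration is (2R,3S,4R), that is 2,3-trans-3,4-trans, with ring B, the hydroxyl and ring D all equatorial on the half-chair of ring C. Because this is the most stable arrangement, one centre fixed in the absolute sense can hold the other two, provided C3 can equilibrate at some stage. C2 (a benzylic ether carbon) and C4 (doubly benzylic) ionise readily under acid, and the five phenols, a catechol among them, are easily oxidised once free, so the masking groups must come off last and under neutral conditions. Ring D has its 4'-hydroxyl para to C4 and ring A has its oxygen (the later O1) ortho to C4. C4 is therefore the exocyclic terminus of a para-quinone methide of ring D placed beside a phenol nucleophile, which is the substrate pattern of an oxa-Michael/1,6-addition annulation with an enal. Two consequences follow: the second oxygen of ring D that is ortho to C4 (O2') must be blocked so that it cannot compete as nucleophile, and the carbon that the enal leaves on C3 must later be exchanged for oxygen with retention.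

## Retrosynthesis

**18 from 17.** The five aryl O–benzyl bonds are cut last. Benzyl is the only protecting group of the end game because hydrogenolysis is neutral and spares the acid-labile C2 and C4 and the oxidation-prone catechol. The forward reaction is asked only to leave the C2–O1 benzylic ether intact.

**17 from 16 and 15.** The C3–O bond is traced back to a C3–acetyl bond. A Baeyer–Villiger oxidation of methyl ketone 15 gives acetate 16, and methanolysis gives alcohol 17. This is preferred over a decarboxylative hydroxylation of the corresponding acid, which runs through a C3 radical. In the Baeyer–Villiger reaction the secondary carbon migrates ahead of methyl and does so with retention, so the configuration set earlier is carried over unchanged.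

**15 from 14, 13 and 12.** The methyl ketone comes from aldehyde 12 by methyl Grignard addition (13), benzylation of the one free phenol (14) and oxidation (15). The Grignard step is placed first so that the β-aryloxy aldehyde, which can open by retro-oxa-Michael reaction under base, is consumed before any carbonate is used.

**12 from 8 and 10 via 11 (key cut).** O1–C2 and C3–C4 are cut together. This removes ring C and all three stereocentres in one step and leaves two flat, achiral or racemic partners: benzhydrol 8 and cinnamaldehyde 10. The neighbouring cuts create less. Arylation of a C4 cation of a preformed flavan-3,4-diol forms only C4–C1' and needs an enantiopure flavan. Closure of O1–C2 by substitution risks the benzylic centre. The forward reaction is asked to release quinone methide 11 from 8 under conditions that an amine catalyst tolerates. It must use only the ring A phenol as oxygen nucleophile, which is why O2' of ring D and O7 of ring A are benzyl ethers. It must also deliver the all-trans aldehyde 12 as one enantiomer.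

**8 from 7, and 7 from 4 and 5 via 6.** The bond between the carbinol carbon and ring A (the later C4–C4a) is cut. Phenol 5 is commercial and needs no protection. A phenylboronic acid template ties phenol and aldehyde together in benzodioxaborin 6 and so fixes the ortho position. The other cut, between the carbinol carbon and ring D, would need an aryl metal reagent with three differentiated oxygens. The 4'-oxygen of ring D travels as an allyl ether, removed from 7 under neutral palladium catalysis to give 8.

**4 from 3, 2 and 1.** Aldehyde 4 is traced to 2-methoxyresorcinol 1 by formylation (2), allylation of the more acidic 4-hydroxyl (3) and benzylation of the chelated 2-hydroxyl (4). The inherent reactivity order of the two hydroxyls of 2 gives exactly the pattern the key step needs.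

**10 from 9.** The enal is cut at its double bond; a formyl-stabilised Wittig reagent homologates commercial aldehyde 9 in one step.

## Roads not taken

**Alternative 1: ring A by benzannulation on the finished stereotriad chain.** The cut removes three bonds of ring A (C8a–C8, C6–C7, C4a–C8a). In the forward direction, photochemical Wolff rearrangement of diazo enone A2 gives a vinylketene. On heating this adds siloxyalkyne A3, and the cyclobutenone formed opens and recloses to phenol A1. The merit is that the resorcinol pattern of ring A arrives regiodefined and with its two oxygens already differentiated, and that each stereocentre is made by a separate, adjustable reaction. For this target the weak points weigh more.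
- All three stereocentres must first be built on an open chain carrying two aryl groups, without help from a ring.
- A2 is a diazo compound bearing ionisable benzylic ethers and has to survive light and heat.
- After A1, ring C must still be closed by substitution at the benzylic C2, where ionisation threatens the configuration.
- The most elaborate step is spent on ring A, which is the one part of the molecule that can be bought as a simple resorcinol ether.

The chosen plan is much shorter and makes ring C and the stereotriad together. What it gives up is the independent control of each centre: it relies on one catalyst-controlled event and on the thermodynamic preference for the all-trans chroman.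

**Alternative 2: asymmetric conjugate arylation and cyclodehydration to a 4H-chromene.** The cut is C4–C4a and O1–C2. Forward, Rh(acac)(C2H4)2 with a chiral diene transfers the 2-hydroxyaryl group of boronic acid A6 to the β-carbon of chalcone A5. The phenol then condenses with the ketone to give 4H-chromene A4 with C4 set. Hydroboration–oxidation of the enol ether of A4, anti to ring D and syn across C2=C3, would then install the C3 hydroxyl and C2 in the required trans,trans sense. This road is better than the chosen one in three respects.
- The C3 oxygen is introduced directly, so the four-step exchange of carbon for oxygen is not needed.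
- All phenols can be benzylated alike, so ring D needs no differentiation of its hydroxyls.
- The overall sequence would probably be several steps shorter.

Its weak points lie in the two central steps.
- A6 is an electron-rich ortho-hydroxyarylboronic acid and is prone to protodeboronation.
- The β-carbon of A5 bears an ortho-substituted, trioxygenated aryl group, which makes the enone a poor and hindered acceptor.
- A4 is an acid- and air-sensitive 2-aryl enol ether.
- C2 and C3 then depend on a kinetic, substrate-controlled hydroboration that cannot be corrected afterwards.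

The chosen plan sets against the shorter count that ring C and all three centres arise in one metal-free catalytic step from stable partners, that C3 is thermodynamically backed, and that no sensitive enol ether is handled. It pays for this with the longer end game.

**Alternative 3: ring A dearomatised, etherified at C8a, then rearomatised.** The cut is C8a–O1. Forward, K2CO3 in methanol cleaves the C2 acetate of dienone A8 and the alkoxide adds to the dienone carbon that becomes C8a. Toluenesulfonic acid then expels methanol and rearomatises ring A to give A7. The merits are real. The oxygen on C2 stays on C2, so no substitution occurs at the benzylic centre. Ring A needs only a para-hydroxyl at the outset. A7 carries a free 7-hydroxyl and is otherwise the fully protected target. The drawbacks are these.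
- The stereotriad must again be assembled on an open chain before the key step.
- The oxidative dearomatisation leading to A8 has to single out ring A in the presence of two other electron-rich rings.
- The rearomatisation exposes the ionisable C2 and C4 to a sulfonic acid.
- The ortho oxygen that this road installs is already present in a resorcinol-type ring A.

Compared with it, the chosen plan uses that ortho oxygen as the nucleophile and needs no redox detour on ring A. Alternative 3 is the safer of the two only with regard to C2, which the chosen plan sets by catalyst control in a reversible oxa-Michael step.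

Key step: step 7

Assumption: the carbinol carbon made in step 8 is carried as a mixture of both epimers because step 10 removes it, and the geometry of the exocyclic double bond of 11 is left open because both forms lead to the same benzylic centre.

The descriptors at C2, C3 and C4 change between 12 and 18 only because substituent priorities change. The spatial arrangement fixed in step 7 (ring B, the C3 substituent and ring D mutually trans) stays the same throughout.

## Route

Step 1
Reactants: 1 2-methoxybenzene-1,3-diol (2-methoxyresorcinol)
Product: 2 2,4-dihydroxy-3-methoxybenzaldehyde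
Conditions: POCl3, DMF, MeCN, 0 °C → rt; then H2O, 50 °C
Reagents that add atoms: N,N-dimethylformamide, CN(C)C=O; water, O
Why: Vilsmeier–Haack formylation; both hydroxyls direct the chloroiminium ion to C4 (equivalent to C6), ortho to one and para to the other, and hydrolysis of the iminium salt releases the aldehyde.

Step 2
Reactants: 2 2,4-dihydroxy-3-methoxybenzaldehyde
Product: 3 2-hydroxy-3-methoxy-4-(prop-2-en-1-yloxy)benzaldehyde
Conditions: allyl bromide, NaHCO3, KI (cat.), MeCN, 60 °C
Reagents that add atoms: allyl bromide, C=CCBr
Why: Williamson etherification; the 4-hydroxyl is the more acidic (para to the formyl group) while the 2-hydroxyl is held in a hydrogen bond to the carbonyl, so a weak base should alkylate O4 only. Allyl survives base, weak acid and heat and is later removed under neutral palladium catalysis without touching benzyl ethers.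

Step 3
Reactants: 3 2-hydroxy-3-methoxy-4-(prop-2-en-1-yloxy)benzaldehyde
Product: 4 2-(benzyloxy)-3-methoxy-4-(prop-2-en-1-yloxy)benzaldehyde
Conditions: BnBr, K2CO3, DMF, 60 °C
Reagents that add atoms: benzyl bromide, BrCc1ccccc1
Why: Williamson etherification of the remaining chelated phenol under more forcing conditions; this benzyl ether blocks the second ortho oxygen of ring D, which would otherwise compete as oxa-Michael nucleophile in step 7.

Step 4
Reactants: 4 2-(benzyloxy)-3-methoxy-4-(prop-2-en-1-yloxy)benzaldehyde; 5 3-(benzyloxy)phenol
Product: 7 rac-[2-(benzyloxy)-3-methoxy-4-(prop-2-en-1-yloxy)phenyl][4-(benzyloxy)-2-hydroxyphenyl]methanol, via benzodioxaborin 6 (not isolated)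
Conditions: PhB(OH)2, EtCO2H (cat.), toluene, reflux (Dean–Stark); then 30% aq H2O2, THF, 0 °C → rt
Reagents that add atoms: none
Why: Boronic acid-templated ortho-hydroxyalkylation of a phenol; the phenyl boronate of 5 binds aldehyde 4 and delivers it to the ortho carbon through a six-membered transition state, giving 6, and of the two ortho positions the one para to the benzyloxy group is less hindered and more activated. Oxidative cleavage of the B–phenyl bond then frees the diol without acid.

Step 5
Reactants: 7 rac-[2-(benzyloxy)-3-methoxy-4-(prop-2-en-1-yloxy)phenyl][4-(benzyloxy)-2-hydroxyphenyl]methanol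
Product: 8 rac-[2-(benzyloxy)-4-hydroxy-3-methoxyphenyl][4-(benzyloxy)-2-hydroxyphenyl]methanol
Conditions: Pd(PPh3)4 (cat.), morpholine, THF, rt
Reagents that add atoms: none
Why: Palladium-catalysed deallylation (Tsuji–Trost type); zerovalent palladium ionises the aryl allyl ether to a π-allyl complex that morpholine intercepts, and the neutral conditions spare the acid-labile benzhydrol and the benzyl ethers.

Step 6
Reactants: 9 3,4-bis(benzyloxy)benzaldehyde
Product: 10 (E)-3-[3,4-bis(benzyloxy)phenyl]prop-2-enal
Conditions: Ph3P=CHCHO, toluene, 90 °C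
Reagents that add atoms: (triphenylphosphoranylidene)acetaldehyde, O=CC=P(c1ccccc1)(c1ccccc1)c1ccccc1
Why: Wittig reaction with a formyl-stabilised ylide; it gives the E-enal in one step, and the electron-rich product enal is less electrophilic than 9, which limits a second homologation.

Step 7
Reactants: 8 rac-[2-(benzyloxy)-4-hydroxy-3-methoxyphenyl][4-(benzyloxy)-2-hydroxyphenyl]methanol; 10 (E)-3-[3,4-bis(benzyloxy)phenyl]prop-2-enal
Product: 12 (2S,3S,4S)-7-(benzyloxy)-4-[2-(benzyloxy)-4-hydroxy-3-methoxyphenyl]-2-[3,4-bis(benzyloxy)phenyl]chromane-3-carbaldehyde, via para-quinone methide 11 (not isolated)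
Conditions: (S)-2-[diphenyl(trimethylsilyloxy)methyl]pyrrolidine (20 mol %), PhCO2H (20 mol %), CH2Cl2, rt
Reagents that add atoms: none
Why: The ammonium benzoate buffer should ionise the doubly donor-stabilised benzhydrol 8 with loss of water to quinone methide 11, which is a vinylogous ester through its 3-benzyloxy group and carries a donor aryl on the methide carbon, while the amine condenses with 10 to the E-iminium ion. The ring A phenol adds to the iminium β-carbon (oxa-Michael, O1–C2), the resulting enamine carbon C3 attacks the methide carbon C4 in a 1,6-addition that rearomatises ring D (C3–C4), and hydrolysis releases 12 and the amine. The closest known reaction type is the amine-catalysed oxa-Michael/1,6-addition cascade of ortho-hydroxyphenyl para-quinone methides with enals to 2,3,4-trisubstituted chromans, joined here to the acid-mediated release of a quinone methide from a hydroxybenzhydrol. Ring C closes in the second bond formation as a 6-exo-trig (enol-exo) cyclisation, since the C4=C1' double bond lies outside the forming ring. C2 is set by the catalyst: the diphenyl(silyloxy)methyl group of the (S)-amine shields the Re face of the β-carbon, oxygen adds to the Si face, and this gives 2S in 12, the arrangement that becomes 2R in 18. C4 is set in the ring closure through a chair-like transition state with ring B and the quinone methide ring both equatorial, and C3, epimerisable through the enamine, settles with its formyl group equatorial and trans to both neighbours. The step needs chemoselectivity for one oxygen nucleophile and one quinone methide, which the substrate secures by leaving only the 4'-hydroxyl of ring D and the ortho hydroxyl of ring A free, and racemic 8 converges because its carbinol carbon becomes planar in 11.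

Step 8
Reactants: 12 (2S,3S,4S)-7-(benzyloxy)-4-[2-(benzyloxy)-4-hydroxy-3-methoxyphenyl]-2-[3,4-bis(benzyloxy)phenyl]chromane-3-carbaldehyde
Product: 13 1-[(2S,3R,4S)-7-(benzyloxy)-4-[2-(benzyloxy)-4-hydroxy-3-methoxyphenyl]-2-[3,4-bis(benzyloxy)phenyl]chroman-3-yl]ethan-1-ol (both epimers at the carbinol carbon)
Conditions: MeMgBr (3 equiv), THF, −78 → 0 °C; then pH 7 buffer
Reagents that add atoms: methylmagnesium bromide, C[Mg]Br
Why: Grignard addition to the aldehyde after the first equivalent has deprotonated the phenol; at low temperature addition should outrun enolisation, and consuming the β-aryloxy aldehyde at once removes the risk of ring opening under the basic conditions used next.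

Step 9
Reactants: 13 1-[(2S,3R,4S)-7-(benzyloxy)-4-[2-(benzyloxy)-4-hydroxy-3-methoxyphenyl]-2-[3,4-bis(benzyloxy)phenyl]chroman-3-yl]ethan-1-ol
Product: 14 1-[(2S,3R,4S)-7-(benzyloxy)-4-[2,4-bis(benzyloxy)-3-methoxyphenyl]-2-[3,4-bis(benzyloxy)phenyl]chroman-3-yl]ethan-1-ol (both epimers at the carbinol carbon)
Conditions: BnBr, K2CO3, acetone, 50 °C
Reagents that add atoms: benzyl bromide, BrCc1ccccc1
Why: Williamson etherification selective for the phenol, which carbonate deprotonates while the secondary alcohol stays neutral; the guaiacol-type phenol must be capped before the oxidants of steps 10 and 11 are used.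

Step 10
Reactants: 14 1-[(2S,3R,4S)-7-(benzyloxy)-4-[2,4-bis(benzyloxy)-3-methoxyphenyl]-2-[3,4-bis(benzyloxy)phenyl]chroman-3-yl]ethan-1-ol
Product: 15 1-[(2S,3S,4S)-7-(benzyloxy)-4-[2,4-bis(benzyloxy)-3-methoxyphenyl]-2-[3,4-bis(benzyloxy)phenyl]chroman-3-yl]ethan-1-one
Conditions: Dess–Martin periodinane, pyridine, CH2Cl2, 0 °C → rt
Reagents that add atoms: none
Why: Dess–Martin oxidation of the secondary alcohol under near-neutral conditions; C3 becomes epimerisable again but already sits in its preferred equatorial, all-trans position.

Step 11
Reactants: 15 1-[(2S,3S,4S)-7-(benzyloxy)-4-[2,4-bis(benzyloxy)-3-methoxyphenyl]-2-[3,4-bis(benzyloxy)phenyl]chroman-3-yl]ethan-1-one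
Product: 16 (2R,3S,4S)-7-(benzyloxy)-4-[2,4-bis(benzyloxy)-3-methoxyphenyl]-2-[3,4-bis(benzyloxy)phenyl]chroman-3-yl acetate
Conditions: mCPBA, NaHCO3, CH2Cl2, 0 °C → rt
Reagents that add atoms: 3-chloroperbenzoic acid, OOC(=O)c1cccc(Cl)c1
Why: Baeyer–Villiger oxidation; in the Criegee intermediate the secondary C3 migrates in preference to methyl and with retention, so the acetyl carbon is replaced by oxygen without change at C3.

Step 12
Reactants: 16 (2R,3S,4S)-7-(benzyloxy)-4-[2,4-bis(benzyloxy)-3-methoxyphenyl]-2-[3,4-bis(benzyloxy)phenyl]chroman-3-yl acetate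
Product: 17 (2R,3S,4S)-7-(benzyloxy)-4-[2,4-bis(benzyloxy)-3-methoxyphenyl]-2-[3,4-bis(benzyloxy)phenyl]chroman-3-ol
Conditions: K2CO3 (cat.), MeOH/THF, rt
Reagents that add atoms: none
Why: Base-catalysed transesterification of the acetate with methanol; only the acyl–oxygen bond is broken, so C3 is untouched, and the product is no longer a carbonyl compound that could open by β-elimination.

Step 13
Reactants: 17 (2R,3S,4S)-7-(benzyloxy)-4-[2,4-bis(benzyloxy)-3-methoxyphenyl]-2-[3,4-bis(benzyloxy)phenyl]chroman-3-ol
Product: 18 (2R,3S,4R)-4-(2,4-dihydroxy-3-methoxyphenyl)-2-(3,4-dihydroxyphenyl)chromane-3,7-diol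
Conditions: H2 (1 atm), Pd(OH)2/C, THF/MeOH, rt
Reagents that add atoms: none
Why: Catalytic hydrogenolysis of the five benzyl ethers; the conditions are neutral and non-oxidising, and at atmospheric pressure the C2–O1 ether of flavan-3-ols is expected to persist.

## Compound list

1 | 2-methoxybenzene-1,3-diol (2-methoxyresorcinol) | COc1c(O)cccc1O | starting material
2 | 2,4-dihydroxy-3-methoxybenzaldehyde | COc1c(O)ccc(C=O)c1O | intermediate
3 | 2-hydroxy-3-methoxy-4-(prop-2-en-1-yloxy)benzaldehyde | COc1c(OCC=C)ccc(C=O)c1O | intermediate
4 | 2-(benzyloxy)-3-methoxy-4-(prop-2-en-1-yloxy)benzaldehyde | COc1c(OCC=C)ccc(C=O)c1OCc1ccccc1 | intermediate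
5 | 3-(benzyloxy)phenol | Oc1cccc(OCc2ccccc2)c1 | starting material
6 | rac-7-(benzyloxy)-4-[2-(benzyloxy)-3-methoxy-4-(prop-2-en-1-yloxy)phenyl]-2-phenyl-4H-1,3,2-benzodioxaborinine | COc1c(OCC=C)ccc(C2OB(c3ccccc3)Oc3cc(OCc4ccccc4)ccc32)c1OCc1ccccc1 | intermediate (not isolated)
7 | rac-[2-(benzyloxy)-3-methoxy-4-(prop-2-en-1-yloxy)phenyl][4-(benzyloxy)-2-hydroxyphenyl]methanol | COc1c(OCC=C)ccc(C(O)c2ccc(OCc3ccccc3)cc2O)c1OCc1ccccc1 | intermediate
8 | rac-[2-(benzyloxy)-4-hydroxy-3-methoxyphenyl][4-(benzyloxy)-2-hydroxyphenyl]methanol | COc1c(O)ccc(C(O)c2ccc(OCc3ccccc3)cc2O)c1OCc1ccccc1 | intermediate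
9 | 3,4-bis(benzyloxy)benzaldehyde | O=Cc1ccc(OCc2ccccc2)c(OCc2ccccc2)c1 | starting material
10 | (E)-3-[3,4-bis(benzyloxy)phenyl]prop-2-enal | O=C/C=C/c1ccc(OCc2ccccc2)c(OCc2ccccc2)c1 | intermediate
11 | 3-(benzyloxy)-4-{[4-(benzyloxy)-2-hydroxyphenyl]methylidene}-2-methoxycyclohexa-2,5-dien-1-one (double bond geometry open) | COC1=C(OCc2ccccc2)C(=Cc2ccc(OCc3ccccc3)cc2O)C=CC1=O | intermediate (not isolated)
12 | (2S,3S,4S)-7-(benzyloxy)-4-[2-(benzyloxy)-4-hydroxy-3-methoxyphenyl]-2-[3,4-bis(benzyloxy)phenyl]chromane-3-carbaldehyde | COc1c(O)ccc([C@@H]2c3ccc(OCc4ccccc4)cc3O[C@H](c3ccc(OCc4ccccc4)c(OCc4ccccc4)c3)[C@H]2C=O)c1OCc1ccccc1 | intermediate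
13 | 1-[(2S,3R,4S)-7-(benzyloxy)-4-[2-(benzyloxy)-4-hydroxy-3-methoxyphenyl]-2-[3,4-bis(benzyloxy)phenyl]chroman-3-yl]ethan-1-ol (both carbinol epimers) | COc1c(O)ccc([C@@H]2c3ccc(OCc4ccccc4)cc3O[C@H](c3ccc(OCc4ccccc4)c(OCc4ccccc4)c3)[C@H]2C(C)O)c1OCc1ccccc1 | intermediate
14 | 1-[(2S,3R,4S)-7-(benzyloxy)-4-[2,4-bis(benzyloxy)-3-methoxyphenyl]-2-[3,4-bis(benzyloxy)phenyl]chroman-3-yl]ethan-1-ol (both carbinol epimers) | COc1c(OCc5ccccc5)ccc([C@@H]2c3ccc(OCc4ccccc4)cc3O[C@H](c3ccc(OCc4ccccc4)c(OCc4ccccc4)c3)[C@H]2C(C)O)c1OCc1ccccc1 | intermediate
15 | 1-[(2S,3S,4S)-7-(benzyloxy)-4-[2,4-bis(benzyloxy)-3-methoxyphenyl]-2-[3,4-bis(benzyloxy)phenyl]chroman-3-yl]ethan-1-one | COc1c(OCc5ccccc5)ccc([C@@H]2c3ccc(OCc4ccccc4)cc3O[C@H](c3ccc(OCc4ccccc4)c(OCc4ccccc4)c3)[C@H]2C(C)=O)c1OCc1ccccc1 | intermediate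
16 | (2R,3S,4S)-7-(benzyloxy)-4-[2,4-bis(benzyloxy)-3-methoxyphenyl]-2-[3,4-bis(benzyloxy)phenyl]chroman-3-yl acetate | COc1c(OCc5ccccc5)ccc([C@@H]2c3ccc(OCc4ccccc4)cc3O[C@H](c3ccc(OCc4ccccc4)c(OCc4ccccc4)c3)[C@H]2OC(C)=O)c1OCc1ccccc1 | intermediate
17 | (2R,3S,4S)-7-(benzyloxy)-4-[2,4-bis(benzyloxy)-3-methoxyphenyl]-2-[3,4-bis(benzyloxy)phenyl]chroman-3-ol | COc1c(OCc5ccccc5)ccc([C@@H]2c3ccc(OCc4ccccc4)cc3O[C@H](c3ccc(OCc4ccccc4)c(OCc4ccccc4)c3)[C@H]2O)c1OCc1ccccc1 | intermediate
18 | (2R,3S,4R)-4-(2,4-dihydroxy-3-methoxyphenyl)-2-(3,4-dihydroxyphenyl)chromane-3,7-diol | COc1c(O)ccc([C@@H]2c3ccc(O)cc3O[C@H](c3ccc(O)c(O)c3)[C@H]2O)c1O | target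

## Step count and least certain steps

Total: 13 steps. Longest linear sequence: 12 steps (steps 1–5 and 7–13); the enal branch (step 6) joins at step 7.

**Step 7 (key step).** Three processes are most likely to go wrong. The unhindered quinone methide may oligomerise before the enamine captures it, by alkylating ring A of a second molecule or by dimerising through its ortho-quinone methide tautomer. Ionisation of 8 may be too slow in the weakly acidic amine buffer. Facial control at C4 may be incomplete, and C4 cannot be corrected afterwards. The fallback separates the release of the quinone methide from acid. It sets out from 8, which with 4-methylbenzenesulfinic acid in CH2Cl2 should give the sulfone 5-(benzyloxy)-2-{[2-(benzyloxy)-4-hydroxy-3-methoxyphenyl](4-methylbenzenesulfonyl)methyl}phenol F1. F1 is stable and can be stored. Under aqueous NaHCO3 in the presence of 10 and the same amine it loses sulfinate by base-induced 1,6-elimination, so that 11 forms slowly beside the iminium ion; the route is rejoined at 12.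

**Step 4.** The likely failure is ionisation of the benzodioxaborin at the very electron-rich diaryl carbon under the acidic reflux, followed by alkylation of a second molecule of 5 (triarylmethane formation), together with slow condensation of the hindered, electron-rich aldehyde. The fallback works without acid and without the boron template. It sets out from 5, which with EtMgBr gives bromo[3-(benzyloxy)phenoxy]magnesium F2. After exchange of ether for CH2Cl2, F2 should add to 4 through a six-membered magnesium chelate at the ortho carbon and return to the route at 7 after neutral work-up.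

**Step 11.** Oxygen insertion at the hindered ketone may be slow, which gives the peracid time to oxidise the electron-rich rings, and the acid formed may epimerise or open the β-aryloxy ketone. The fallback replaces the ionic 1,2-shift by a radical decarboxylation and sets out from 12.
- Mitsunobu benzylation of the phenol (BnOH, PPh3, DIAD) gives (2S,3S,4S)-7-(benzyloxy)-4-[2,4-bis(benzyloxy)-3-methoxyphenyl]-2-[3,4-bis(benzyloxy)phenyl]chromane-3-carbaldehyde F3.
- Pinnick oxidation (NaClO2, NaH2PO4, 2-methylbut-2-ene) gives the chromane-3-carboxylic acid F4.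
- Coupling with N-hydroxypyridine-2-thione gives the Barton ester F5.
- Photolysis of F5 under O2 with t-BuSH gives the C3 hydroperoxide F6, in which oxygen is taken up anti to the two flanking aryl groups.
- PPh3 reduces F6 to 17, where the route is rejoined.

**Step 6.** The electron-rich aldehyde may react slowly with the stabilised ylide, and the product enal may be homologated a second time to the dienal. The fallback is the three-step ester route and sets out from 9. Horner–Wadsworth–Emmons reaction with triethyl phosphonoacetate and NaH gives ethyl (E)-3-[3,4-bis(benzyloxy)phenyl]prop-2-enoate F7. DIBAL-H reduces it to (E)-3-[3,4-bis(benzyloxy)phenyl]prop-2-en-1-ol F8, and MnO2 oxidises F8 to 10.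

## Further compounds

F1 | step 7 | rac-5-(benzyloxy)-2-{[2-(benzyloxy)-4-hydroxy-3-methoxyphenyl](4-methylbenzenesulfonyl)methyl}phenol | COc1c(O)ccc(C(c2ccc(OCc3ccccc3)cc2O)S(=O)(=O)c2ccc(C)cc2)c1OCc1ccccc1
F2 | step 4 | bromo[3-(benzyloxy)phenoxy]magnesium | Br[Mg]Oc1cccc(OCc2ccccc2)c1
F3 | step 11 | (2S,3S,4S)-7-(benzyloxy)-4-[2,4-bis(benzyloxy)-3-methoxyphenyl]-2-[3,4-bis(benzyloxy)phenyl]chromane-3-carbaldehyde | COc1c(OCc5ccccc5)ccc([C@@H]2c3ccc(OCc4ccccc4)cc3O[C@H](c3ccc(OCc4ccccc4)c(OCc4ccccc4)c3)[C@H]2C=O)c1OCc1ccccc1
F4 | step 11 | (2S,3S,4S)-7-(benzyloxy)-4-[2,4-bis(benzyloxy)-3-methoxyphenyl]-2-[3,4-bis(benzyloxy)phenyl]chromane-3-carboxylic acid | COc1c(OCc5ccccc5)ccc([C@@H]2c3ccc(OCc4ccccc4)cc3O[C@H](c3ccc(OCc4ccccc4)c(OCc4ccccc4)c3)[C@H]2C(=O)O)c1OCc1ccccc1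
F5 | step 11 | 2-thioxopyridin-1(2H)-yl (2S,3S,4S)-7-(benzyloxy)-4-[2,4-bis(benzyloxy)-3-methoxyphenyl]-2-[3,4-bis(benzyloxy)phenyl]chromane-3-carboxylate | COc1c(OCc5ccccc5)ccc([C@@H]2c3ccc(OCc4ccccc4)cc3O[C@H](c3ccc(OCc4ccccc4)c(OCc4ccccc4)c3)[C@H]2C(=O)ON6C=CC=CC6=S)c1OCc1ccccc1
F6 | step 11 | (2R,3S,4S)-7-(benzyloxy)-4-[2,4-bis(benzyloxy)-3-methoxyphenyl]-2-[3,4-bis(benzyloxy)phenyl]chroman-3-yl hydroperoxide | COc1c(OCc5ccccc5)ccc([C@@H]2c3ccc(OCc4ccccc4)cc3O[C@H](c3ccc(OCc4ccccc4)c(OCc4ccccc4)c3)[C@H]2OO)c1OCc1ccccc1
F7 | step 6 | ethyl (E)-3-[3,4-bis(benzyloxy)phenyl]prop-2-enoate | CCOC(=O)/C=C/c1ccc(OCc2ccccc2)c(OCc2ccccc2)c1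
F8 | step 6 | (E)-3-[3,4-bis(benzyloxy)phenyl]prop-2-en-1-ol | OC/C=C/c1ccc(OCc2ccccc2)c(OCc2ccccc2)c1
A1 | alternative 1 | benzannulation product: open C2–C4 chain with 2-hydroxy-4-(triisopropylsilyloxy)phenyl and 2,4-bis(benzyloxy)-3-methoxyphenyl on C4, benzyloxy on C3, tert-butyldimethylsilyloxy and 3,4-bis(benzyloxy)phenyl on C2 | COc1c(OCc4ccccc4)ccc([C@H](c3ccc(O[Si](C(C)C)(C(C)C)C(C)C)cc3O)[C@H](OCc4ccccc4)[C@@H](O[Si](C)(C)C(C)(C)C)c3ccc(OCc4ccccc4)c(OCc4ccccc4)c3)c1OCc4ccccc4
A2 | alternative 1 | (E)-6-(benzyloxy)-5-[2,4-bis(benzyloxy)-3-methoxyphenyl]-7-[3,4-bis(benzyloxy)phenyl]-7-(tert-butyldimethylsilyloxy)-1-diazohept-3-en-2-one with the chain configuration of A1 | COc1c(OCc4ccccc4)ccc([C@H](/C=C/C(=O)C=[N+]=[N-])[C@H](OCc4ccccc4)[C@@H](O[Si](C)(C)C(C)(C)C)c3ccc(OCc4ccccc4)c(OCc4ccccc4)c3)c1OCc4ccccc4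
A3 | alternative 1 | (ethynyloxy)tri(propan-2-yl)silane | C#CO[Si](C(C)C)(C(C)C)C(C)C
A4 | alternative 2 | (4S)-7-(benzyloxy)-4-[2,4-bis(benzyloxy)-3-methoxyphenyl]-2-[3,4-bis(benzyloxy)phenyl]-4H-chromene | COc1c(OCc4ccccc4)ccc([C@@H]2c3ccc(OCc4ccccc4)cc3OC(c3ccc(OCc4ccccc4)c(OCc4ccccc4)c3)=C2)c1OCc4ccccc4
A5 | alternative 2 | (E)-3-[2,4-bis(benzyloxy)-3-methoxyphenyl]-1-[3,4-bis(benzyloxy)phenyl]prop-2-en-1-one | COc1c(OCc2ccccc2)ccc(/C=C/C(=O)c2ccc(OCc3ccccc3)c(OCc3ccccc3)c2)c1OCc1ccccc1
A6 | alternative 2 | [4-(benzyloxy)-2-hydroxyphenyl]boronic acid | OB(O)c1ccc(OCc2ccccc2)cc1O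
A7 | alternative 3 | (2R,3S,4S)-3-(benzyloxy)-4-[2,4-bis(benzyloxy)-3-methoxyphenyl]-2-[3,4-bis(benzyloxy)phenyl]chroman-7-ol | COc1c(OCc4ccccc4)ccc([C@@H]2c3ccc(O)cc3O[C@H](c3ccc(OCc4ccccc4)c(OCc4ccccc4)c3)[C@H]2OCc4ccccc4)c1OCc4ccccc4
A8 | alternative 3 | 4-methoxycyclohexa-2,5-dien-1-one carrying on C4 the chain CH(2,4-bis(benzyloxy)-3-methoxyphenyl)–CH(OBn)–CH(OAc)–[3,4-bis(benzyloxy)phenyl] with the configuration of A7 | CC(=O)O[C@H](c1ccc(OCc2ccccc2)c(OCc2ccccc2)c1)[C@@H](OCc1ccccc1)[C@H](c1ccc(OCc2ccccc2)c(OC)c1OCc1ccccc1)C1(OC)C=CC(=O)C=C1
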